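All runs were generated by integration for an exercise; scatter was added.

Read the lifetime of intermediate A off Wednesday's run before anything else.

| flask | starting material | protic impurity | remark | time |
|---|---|---|---|---|
| Wednesday's | 0.050 M | 0.010 M | run made earlier |  |
| Monday's | 0.050 M | 0.0050 M | run made earlier |  |
| Tuesday's | 0.050 M | 0.020 M | run made earlier |  |
| eta | 0.050 M (fed, over 0.800 h) | 0.0100 M | all but starting material at the start; starting material goes in evenly over 0.800 h, the run ends at 1.0 h | 1.0 h |
| zeta | 0.050 M | 0.0100 M | a closed flask charged with all of it at once and left for 1.0 h | 1.0 h |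
| beta | 0.050 M | 0.0100 M | plug flow through a tube for 1.0 h, no back-mixing | 1.0 h |
| alpha | 0.050 M | 0.0100 M | one stirred flow tank at steady state, fed with the mixture as stated, mean residence time 1.0 h |  |

| run | time / min | intermediate A / % | target / % |
|---|---|---|---|
| Wednesday's | 8.00 | 77.8 | 0.6 |
| Wednesday's | 20.0 | 58.6 | 0 |
| Wednesday's | 40.0 | 35.9 | 6.2 |
| Wednesday's | 60.0 | 20.0 | 10.1 |
| Monday's | 6.00 | 80.3 | 0 |
| Monday's | 15.0 | 70.7 | 0.7 |
| Monday's | 30.0 | 47.3 | 1.8 |
| Monday's | 50.0 | 29.0 | 7.3 |
| Tuesday's | 4.00 | 70.5 | 2.6 |
| Tuesday's | 8.00 | 73.6 | 1.2 |
| Tuesday's | 20.0 | 54.3 | 1.4 |
| Tuesday's | 50.0 | 25.9 | 5.4 |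

(readings scatter by 1 percentage point)

- the stated concentrations are those of everything mixed, before any reaction; amounts are the same in each set-up
- what was read earlier has a scatter of 1 percentage point, one standard deviation
- the feed brings no volume worth counting
- the earlier runs were made in a closed, stirred flask

- the set-up with the highest amount of intermediate A at the outlet or at the end, in percent of the starting material put in ("none" if the first two lie within 2 percentage points) (eta / zeta / beta / alpha / none)
- amount of intermediate A at the outlet or at the end, in percent of the starting material put in, eta
- amount of intermediate A at the outlet or at the end, in percent of the starting material put in, zeta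
- amount of intermediate A at the outlet or at the end, in percent of the starting material put in, beta
- amount of intermediate A at the outlet or at the end, in percent of the starting material put in, alpha

In Wednesday's run, intermediate A falls from 77.8 % at 8.00 min to 20.0 % at 60.0 min. So I read 38.3 min as its first-order lifetime, the time in which it falls by a factor of e. The first reading already stands high, so I treat intermediate A as formed on entry and let each portion age from then.

In zeta and beta, each portion ages for 1.0 h, so I reckon that 20.9 % survives. In eta, portions enter evenly over 0.800 h and age for less, so the average over the feed gives 41.7 %. In the stirred tank alpha, the survival is one over one plus residence time per lifetime, which gives 38.9 %. I rank eta first, and my figures stand before any loss to protic impurity.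

The forecast allows for that loss. It gives 41 % for eta, since “late-fed material has less time to decay”, with 21 % for zeta, 21 % for beta and 37 % for alpha, and it names eta as best.

The simulation gives 41.3 % for eta, 20.6 % for zeta, 20.6 % for beta and 35.1 % for alpha, so eta is highest.

starting material → intermediate A (k = 0.00680 s⁻¹); intermediate A → intermediate B (k = 4.40 × 10⁻⁴ s⁻¹); intermediate B → target (k = 5.70 × 10⁻⁵ s⁻¹); starting material + intermediate B → side product (k = 0.00230 L mol⁻¹ s⁻¹); starting material + protic impurity → quenched substrate (k = 0.0500 L mol⁻¹ s⁻¹) With the step from starting material and intermediate B to side product struck out, eta gives 41.5 %. Carrying the 41.3 % of eta forward by the lifetime to 2.5 h gives 3.94 %, and the eta flask read at that time holds 3.84 %.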